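**Strategy.** The cyclopentane ring (C1–C5) holds a β-hydroxy ketone retron, C2(=O)–C3H2–C4(OH)(i-Pr), carried on the cis-related C1 (quaternary, methyl) and C5 of the cycloheptene ring. The ring is closed last at C3–C4: SmI2 turns a C1 bromoacetyl group into a samarium enolate that adds to the neighbouring C5 isobutyryl ketone, giving the ring, the C4 carbinol stereocentre and the C2 ketone in one operation. The precursor is a cycloheptene with cis bromoacetyl (on C1, beside methyl) and isobutyryl (on C5) groups and a trans C6 silyl ether. C6 comes from the chiral pool, C5 and C1 from a chelate-controlled Ireland–Claisen rearrangement, and the seven-membered ring from metathesis.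

Key step: step 12

Remark: locants C1–C10 of the bicycle (C1 quaternary fusion carbon with methyl, C2 O-angeloyl, C3 CH2, C4 isopropyl carbinol, C5 fusion CH, C6 O-aroyl, C7 CH2, C8(Me)=C9, C10 CH2) are used for every intermediate; in these locants the cis-fused target is (1R,2S,4S,5R,6R).

**Step 1**
Reactants: 1 but-2-yn-1-ol
Product: 3 (Z)-3-iodobut-2-en-1-ol, via cyclic vinylalanate 2 (not isolated)
Conditions: NaAlH2(OCH2CH2OMe)2, THF, 0 °C to rt; then I2, THF, −78 °C
Reagents that add atoms: iodine, II; sodium bis(2-methoxyethoxy)aluminium hydride, [Na+].[AlH2-](OCCOC)OCCOC (aluminium of 2 only)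
Why: hydroxyl-directed trans-hydroalumination of the propargylic alcohol delivers hydride to C2 and aluminium to C3 inside a five-membered chelate, and iodinolysis with retention should give the Z iodide.

**Step 2**
Reactants: 3 (Z)-3-iodobut-2-en-1-ol
Product: 4 (Z)-3-methylhexa-2,5-dien-1-ol
Conditions: allylSnBu3, Pd(PPh3)4 (5 mol%), CuI (10 mol%), DMF, 40 °C
Reagents that add atoms: allyltributylstannane, C=CC[Sn](CCCC)(CCCC)CCCC
Why: Stille coupling of an alkenyl iodide proceeds with retention of alkene geometry, so the allyl group should end cis to CH2OH.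

**Step 3**
Reactants: 5 ethyl (S)-4-chloro-3-hydroxybutanoate
Product: 6 ethyl (S)-3,4-epoxybutanoate
Conditions: Ag2O, 1,2-dimethoxyethane, 60 °C
Reagents that add atoms: none
Why: silver-assisted intramolecular Williamson closure forms the epoxide without a soluble base, which avoids elimination to the 4-hydroxycrotonate; the carbinol centre is not touched.

**Step 4**
Reactants: 6 ethyl (S)-3,4-epoxybutanoate
Product: 7 ethyl (R)-3-hydroxy-5-methylhex-5-enoate
Conditions: CH2=C(Me)MgBr, CuI (10 mol%), THF, −40 °C
Reagents that add atoms: isopropenylmagnesium bromide, C=C(C)[Mg]Br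
Why: copper-catalysed Grignard opening of the terminal epoxide at its CH2 end outruns ester addition at low temperature and leaves the stereocentre (future C6) untouched, the descriptor changing only by priority.

**Step 5**
Reactants: 7 ethyl (R)-3-hydroxy-5-methylhex-5-enoate; 4 (Z)-3-methylhexa-2,5-dien-1-ol
Product: 8 (2Z)-3-methylhexa-2,5-dien-1-yl (3R)-3-hydroxy-5-methylhex-5-enoate
Conditions: ClBu2SnOSnBu2Cl (5 mol%), toluene, reflux (−EtOH)
Reagents that add atoms: none
Why: distannoxane-catalysed transesterification is neutral, is driven by removal of ethanol, and should favour the primary allylic alcohol over the hindered secondary hydroxyl of 7.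

**Step 6**
Reactants: 8 (2Z)-3-methylhexa-2,5-dien-1-yl (3R)-3-hydroxy-5-methylhex-5-enoate
Product: 10 (2R,3R)-3-hydroxy-5-methyl-2-[(3S)-3-methylhexa-1,5-dien-3-yl]hex-5-enoic acid, via dilithium alkoxide enolate 9 (not isolated)
Conditions: LiN(i-Pr)2 (2.3 equiv), THF, −78 °C to rt; then 1 M HCl
Reagents that add atoms: lithium diisopropylamide, [Li]N(C(C)C)C(C)C (lithium of 9 only)
Why: Ireland–Claisen (ester enolate Claisen) rearrangement of the lithium-bridged alkoxide–enolate: the chelate fixes the enolate geometry and shields the face next to the C7 chain so that C1 bonds to C5 anti to the C6 oxygen (as in Fráter–Seebach alkylation), and the chair transition state of the Z alkene (methyl equatorial, allyl axial) sets the quaternary C1 relative to C5.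

**Step 7**
Reactants: 10 (2R,3R)-3-hydroxy-5-methyl-2-[(3S)-3-methylhexa-1,5-dien-3-yl]hex-5-enoic acid
Product: 12 (2R,3R)-3-(tert-butyldimethylsilyloxy)-5-methyl-2-[(3S)-3-methylhexa-1,5-dien-3-yl]hex-5-enoic acid, via bis-silyl derivative 11 (not isolated)
Conditions: TBSOTf (2.3 equiv), 2,6-lutidine, CH2Cl2, 0 °C; then AcOH, THF/H2O, rt
Reagents that add atoms: tert-butyldimethylsilyl triflate, CC(C)(C)[Si](C)(C)OS(=O)(=O)C(F)(F)F
Why: silylation of hydroxyl and carboxyl followed by selective hydrolysis of the labile silyl ester should give the silyl ether acid; no stereocentre is affected.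

**Step 8**
Reactants: 12 silyl ether acid
Product: 14 (4R,5R)-5-(tert-butyldimethylsilyloxy)-2,7-dimethyl-4-[(3S)-3-methylhexa-1,5-dien-3-yl]oct-7-en-3-one, via acid chloride 13 (not isolated)
Conditions: Me2C=C(Cl)NMe2, CH2Cl2, 0 °C to rt; then i-PrMgCl, Fe(acac)3 (3 mol%), THF, −78 °C
Reagents that add atoms: isopropylmagnesium chloride, CC(C)[Mg]Cl; 1-chloro-N,N,2-trimethylprop-1-en-1-amine, CC(C)=C(Cl)N(C)C (chlorine of 13 only)
Why: neutral acid chloride formation spares the silyl ether, and iron-catalysed Grignard acylation should stop at the ketone at −78 °C, too cold for enolisation at C5.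

**Step 9**
Reactants: 14 triene ketone
Product: 15 (1S,5R,6R)-6-(tert-butyldimethylsilyloxy)-5-isobutyryl-1,8-dimethyl-1-vinylcyclohept-8-ene (route locants; isobutyryl cis to vinyl, trans to silyloxy)
Conditions: second-generation Grubbs catalyst (H2IMes)(PCy3)Cl2Ru=CHPh (5 mol%), CH2Cl2, 40 °C
Reagents that add atoms: none
Why: ring-closing metathesis should start at the unhindered allyl terminus, whose ruthenium carbene can only reach the methallyl group to close the seven-membered ring with the trisubstituted C8=C9 alkene, the vinyl group on the quaternary carbon being a poor metathesis partner.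

**Step 10**
Reactants: 15 vinylcycloheptene
Product: 16 (1R,5R,6R)-1-acetyl-6-(tert-butyldimethylsilyloxy)-5-isobutyryl-1,8-dimethylcyclohept-8-ene (route locants)
Conditions: PdCl2 (10 mol%), CuCl (1 equiv), O2 (1 atm), DMF/H2O (7:1), rt
Reagents that add atoms: water, O
Why: Tsuji–Wacker oxidation should convert only the monosubstituted vinyl group into a methyl ketone with Markovnikov selectivity, the trisubstituted ring alkene being inert.

**Step 11**
Reactants: 16 methyl ketone
Product: 18 (1R,5R,6R)-1-(bromoacetyl)-6-(tert-butyldimethylsilyloxy)-5-isobutyryl-1,8-dimethylcyclohept-8-ene (route locants; acyl groups cis), via trimethylsilyl enol ether 17 (not isolated)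
Conditions: LiN(SiMe3)2, TMSCl, THF, −78 °C; then NBS, THF, −78 to 0 °C
Reagents that add atoms: N-bromosuccinimide, O=C1CCC(=O)N1Br; chlorotrimethylsilane, C[Si](C)(C)Cl (silicon of 17 only)
Why: kinetic deprotonation with in-situ silyl trapping should occur only at the acetyl methyl group (C3), the other α positions being tertiary, and bromination of the silyl enol ether is much faster than attack on the ring alkene.

**Step 12**
Reactants: 18 bromoketone
Product: 20 (1R,4S,5R,6R)-6-(tert-butyldimethylsilyloxy)-4-hydroxy-4-isopropyl-1,8-dimethyl-cis-hydroazulen-2-one (route locants), via samarium enolate 19 (not isolated)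
Conditions: SmI2 (2.2 equiv), THF, −78 to −40 °C; then aq. NH4Cl
Reagents that add atoms: samarium diiodide, I[Sm]I (samarium of 19 only)
Why: Two single-electron transfers from divalent samarium cleave the C3–Br bond and give the trivalent samarium enolate 19 regiospecifically at C3 (C1 is quaternary), whose carbon adds to the C4 carbonyl of the isobutyryl group held cis on C5; this is a samarium Reformatsky-type intramolecular aldol of an α-halo ketone. The cyclopentane closes in the 5-(enolendo)-exo-trig mode, because the enolate C2=C3 bond lies inside the new ring; this is the same mode as the cyclisation of 1,4-diketones to 3-hydroxycyclopentanones, and the cis 1,2-placement of the acyl groups next to the quaternary C1 holds the reacting carbons close. The one new stereocentre, C4, is substrate-controlled: C3 can only reach the carbonyl face turned towards C1, and in that geometry isopropyl sits beside H5 and away from the silyloxy-bearing C6, so the hydroxyl should end cis to C6 on the concave face and isopropyl on the convex face. The step needs C–Br reduction to win over ketone reduction, which the far faster reduction of the α-bromo ketone at −78 °C and the limit of two equivalents of SmI2 secure. It also needs the β-hydroxy ketone to survive, which the neutral medium and buffered quench secure by preventing retro-aldol cleavage, dehydration and loss of the β-silyloxy group.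

**Step 13**
Reactants: 20 hydroxy ketone
Product: 21 (1R,2S,4S,5R,6R)-6-(tert-butyldimethylsilyloxy)-4-isopropyl-1,8-dimethyl-cis-hydroazulene-2,4-diol (route locants; hydroxyls cis)
Conditions: LiBH(s-Bu)3, THF, −78 °C; then aq. NH4Cl
Reagents that add atoms: none
Why: steric approach control: the bulky trialkylborohydride should attack the cyclopentanone from the convex face, since the C10 methylene and the C4 oxygen close the concave face, placing the C2 hydroxyl cis to the C4 hydroxyl (a chelate between the C2 carbonyl and the C4 oxygen is not possible in this ring and is not invoked).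

**Step 14**
Reactants: 21 diol; 22 angelic acid
Product: 23 C2 angelate of 21
Conditions: 22, 2,4,6-Cl3C6H2COCl, Et3N, toluene, rt; then 21, 80 °C
Reagents that add atoms: none
Why: Yamaguchi esterification through the mixed anhydride, run without a nucleophilic catalyst, should acylate only the secondary C2 hydroxyl and keep the Z geometry of the angelate.

**Step 15**
Reactants: 23 silyl ether angelate
Product: 24 C6 alcohol
Conditions: HF·pyridine, THF/pyridine, 0 °C to rt
Reagents that add atoms: none
Why: fluoride-driven Si–O cleavage under buffered conditions should free the C6 hydroxyl without isomerising the angelate or disturbing the tertiary alcohol.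

**Step 16**
Reactants: 24 C6 alcohol; 25 3,4,5-trimethoxybenzoyl chloride
Product: 26 target
Conditions: 25, Et3N, DMAP (cat.), CH2Cl2, rt
Reagents that add atoms: none
Why: DMAP-catalysed acyl transfer should esterify the secondary C6 hydroxyl only, the tertiary C4 hydroxyl being too hindered; no stereocentre is touched.

**Compound list**

1 | but-2-yn-1-ol | CC#CCO | starting material
2 | sodium cyclic vinylalanate of 1 (aluminium on C3, bridged to oxygen) | CC1=CCO[Al-]1(OCCOC)OCCOC.[Na+] | intermediate
3 | (Z)-3-iodobut-2-en-1-ol | I/C(C)=C\CO | intermediate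
4 | (Z)-3-methylhexa-2,5-dien-1-ol | C=CC/C(C)=C\CO | intermediate
5 | ethyl (S)-4-chloro-3-hydroxybutanoate | CCOC(=O)C[C@H](O)CCl | starting material
6 | ethyl (S)-3,4-epoxybutanoate | CCOC(=O)C[C@H]1CO1 | intermediate
7 | ethyl (R)-3-hydroxy-5-methylhex-5-enoate | CCOC(=O)C[C@H](O)CC(C)=C | intermediate
8 | (2Z)-3-methylhexa-2,5-dien-1-yl (3R)-3-hydroxy-5-methylhex-5-enoate | C=CC/C(C)=C\COC(=O)C[C@H](O)CC(C)=C | intermediate
9 | dilithium alkoxide enolate of 8 (enolate oxygen cis to C6) | [Li]O/C(OC/C=C(C)\CC=C)=C\[C@H](O[Li])CC(C)=C | intermediate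
10 | (2R,3R)-3-hydroxy-5-methyl-2-[(3S)-3-methylhexa-1,5-dien-3-yl]hex-5-enoic acid | C=C[C@](C)(CC=C)[C@@H](C(=O)O)[C@H](O)CC(C)=C | intermediate
11 | tert-butyldimethylsilyl ester of 12 (bis-silyl derivative of 10) | C=C[C@](C)(CC=C)[C@@H](C(=O)O[Si](C)(C)C(C)(C)C)[C@H](O[Si](C)(C)C(C)(C)C)CC(C)=C | intermediate
12 | (2R,3R)-3-(tert-butyldimethylsilyloxy)-5-methyl-2-[(3S)-3-methylhexa-1,5-dien-3-yl]hex-5-enoic acid | C=C[C@](C)(CC=C)[C@@H](C(=O)O)[C@H](O[Si](C)(C)C(C)(C)C)CC(C)=C | intermediate
13 | acid chloride of 12 | C=C[C@](C)(CC=C)[C@@H](C(Cl)=O)[C@H](O[Si](C)(C)C(C)(C)C)CC(C)=C | intermediate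
14 | (4R,5R)-5-(tert-butyldimethylsilyloxy)-2,7-dimethyl-4-[(3S)-3-methylhexa-1,5-dien-3-yl]oct-7-en-3-one | C=C[C@](C)(CC=C)[C@@H](C(=O)C(C)C)[C@H](O[Si](C)(C)C(C)(C)C)CC(C)=C | intermediate
15 | (1S,5R,6R)-6-(tert-butyldimethylsilyloxy)-5-isobutyryl-1,8-dimethyl-1-vinylcyclohept-8-ene (route locants) | C=C[C@]1(C)CC=C(C)C[C@@H](O[Si](C)(C)C(C)(C)C)[C@@H]1C(=O)C(C)C | intermediate
16 | (1R,5R,6R)-1-acetyl-6-(tert-butyldimethylsilyloxy)-5-isobutyryl-1,8-dimethylcyclohept-8-ene (route locants) | CC(=O)[C@]1(C)CC=C(C)C[C@@H](O[Si](C)(C)C(C)(C)C)[C@@H]1C(=O)C(C)C | intermediate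
17 | trimethylsilyl enol ether of 16 (C2=C3) | C=C(O[Si](C)(C)C)[C@]1(C)CC=C(C)C[C@@H](O[Si](C)(C)C(C)(C)C)[C@@H]1C(=O)C(C)C | intermediate
18 | (1R,5R,6R)-1-(bromoacetyl)-6-(tert-butyldimethylsilyloxy)-5-isobutyryl-1,8-dimethylcyclohept-8-ene (route locants) | BrCC(=O)[C@]1(C)CC=C(C)C[C@@H](O[Si](C)(C)C(C)(C)C)[C@@H]1C(=O)C(C)C | intermediate
19 | diiodosamarium enolate from 18 (trivalent samarium on the C2 oxygen, C2=C3) | C=C(O[Sm](I)I)[C@]1(C)CC=C(C)C[C@@H](O[Si](C)(C)C(C)(C)C)[C@@H]1C(=O)C(C)C | intermediate
20 | (1R,4S,5R,6R)-6-(tert-butyldimethylsilyloxy)-4-hydroxy-4-isopropyl-1,8-dimethyl-cis-hydroazulen-2-one (route locants) | O=C1C[C@](O)(C(C)C)[C@H]2[C@H](O[Si](C)(C)C(C)(C)C)CC(C)=CC[C@@]12C | intermediate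
21 | (1R,2S,4S,5R,6R)-6-(tert-butyldimethylsilyloxy)-4-isopropyl-1,8-dimethyl-cis-hydroazulene-2,4-diol (route locants) | O[C@H]1C[C@](O)(C(C)C)[C@H]2[C@H](O[Si](C)(C)C(C)(C)C)CC(C)=CC[C@@]12C | intermediate
22 | angelic acid, (Z)-2-methylbut-2-enoic acid | C/C=C(/C)C(=O)O | starting material
23 | C2 angelate of 21 | C/C=C(/C)C(=O)O[C@H]1C[C@](O)(C(C)C)[C@H]2[C@H](O[Si](C)(C)C(C)(C)C)CC(C)=CC[C@@]12C | intermediate
24 | C2 angelate with free C6 hydroxyl | C/C=C(/C)C(=O)O[C@H]1C[C@](O)(C(C)C)[C@H]2[C@H](O)CC(C)=CC[C@@]12C | intermediate
25 | 3,4,5-trimethoxybenzoyl chloride | COc1cc(C(=O)Cl)cc(OC)c1OC | starting material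
26 | target: (1R,2S,4S,5R,6R)-2-angeloyloxy-4-hydroxy-4-isopropyl-1,8-dimethyl-cis-hydroazulen-8-en-6-yl 3,4,5-trimethoxybenzoate (route locants) | C/C=C(/C)C(=O)O[C@H]1C[C@](O)(C(C)C)[C@H]2[C@H](OC(=O)c3cc(OC)c(OC)c(OC)c3)CC(C)=CC[C@@]12C | target

**Totals.** 16 steps in all. Longest linear sequence: 14 steps (5 to 26, steps 3–16).

**Steps most likely to fail**

1. Step 12. The samarium enolate may be protonated faster than it cyclises through the strained enolendo geometry, returning the methyl ketone, or the hindered aldolate may revert by retro-aldol cleavage on warming. Fallback: a Lewis-acid Mukaiyama aldol in place of the reductive enolate. Setting out from 16, the trimethylsilyl enol ether 17 is made as in the first half of step 11 and isolated. Treatment with TiCl4 in CH2Cl2 at −78 °C should activate the C4 ketone and close the same C3–C4 bond. Aqueous work-up should rejoin the route at 20 (no compound outside the list is made, F0).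

2. Step 6. The lithium enolate may be lost by ketene elimination before the slow rearrangement that builds the quaternary carbon, or facial selectivity may erode if the chelate opens.

3. Step 13. Facial selectivity at the C2 carbonyl may be poor, with hydride delivered from the concave face. Fallback: thermodynamic control by electron-transfer reduction in place of kinetic hydride delivery. Setting out from 20, Li in liquid NH3/THF with t-BuOH at −78 °C should give the more stable alcohol. In that alcohol the C2 hydroxyl is trans to the C1 methyl group, clear of the C4 isopropyl group and hydrogen-bonded to the C4 hydroxyl. The route is rejoined at 21 (no compound outside the list is made, F0).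

**Further compounds**

F0 | step 12 | none | none
F0 | step 13 | none | none
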